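**Retrosynthetic overview**
1. The C1′–Ph bond is cut first. The benzylic carbon is taken as one of three equivalent formyl groups of a threefold-symmetric trialdehyde, 2,4,6-trihydroxybenzene-1,3,5-tricarbaldehyde (2), made from phloroglucinol (1). The phenyl group comes from phenylmagnesium bromide (3).
2. The C5–C1′ and C4–O bonds are cut together: hetero-Diels–Alder reaction of the endocyclic E-alkene of (−)-β-caryophyllene (4) with an o-quinone methide.
3. Both cuts are made in one flask. A single addition of 3 to 2 breaks the symmetry (5, 6), loss of water breaks the aromaticity (7), and the cycloaddition restores it and gives the target (8).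
4. Ring order: the arene (from 1) and the cyclobutane and nine-membered ring (from 4) are bought. The dihydropyran ring is the only ring made, and it is made last. C1 and C9 come from 4; C4, C5 and C1′ are set in the cycloaddition.

Assumption: commercial (−)-β-caryophyllene is the natural (1R,9S,4E) enantiomer; the terpene carbons are numbered as in caryophyllane and the benzylic carbon is C1′, which makes the target 1R,4R,5S,9S,1′R.

**Step 1**
Reactants: 1 phloroglucinol (benzene-1,3,5-triol)
Product: 2 2,4,6-trihydroxybenzene-1,3,5-tricarbaldehyde
Conditions: hexamethylenetetramine (2.2 equiv), CF3CO2H, 100 °C, 2.5 h; then 3 M HCl, 100 °C, 1 h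
Reagents that add atoms: hexamethylenetetramine, C1N2CN3CN1CN(C2)C3 (the three formyl carbons); water, O (the three formyl oxygens)
Why: Threefold Duff formylation, in which the electron-rich triol is aminomethylated at each free position by the iminium ions that hexamethylenetetramine gives in CF3CO2H, each benzylamine is oxidised to the iminium by hydride transfer and then hydrolysed to the aldehyde; no stereocentre is formed.

**Step 2**
Reactants: 2 2,4,6-trihydroxybenzene-1,3,5-tricarbaldehyde; 3 phenylmagnesium bromide; 4 (−)-β-caryophyllene
Product: 8 the target (1R,4R,5S,9S,1′R), via magnesium alkoxide 5 (not isolated), via benzhydrol 6 (not isolated), via o-quinone methide 7 (not isolated)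
Conditions: 3 (4.0 equiv), LiCl (4 equiv), THF, −40 → 20 °C, 3 h; then 1 M HCl (to pH 3), 4 (3 equiv), THF/H2O, 80 °C, 16 h, sealed tube
Reagents that add atoms: none
Why: Proposed new method: three equivalents of 3 deprotonate 2 and the fourth adds once to a magnesium-chelated formyl group (closest known type: aryl Grignard 1,2-addition to unprotected salicylaldehydes), which breaks the threefold symmetry and gives 5; acid frees 6, the carbinol that also lies on the Knoevenagel path to such quinone methides, so it loses water on warming to the dearomatised heterodiene 7 (every ring position is substituted, so 7 cannot oligomerise through the arene), and 7 is trapped by the strained E-alkene of 4 in an inverse-electron-demand hetero-Diels–Alder reaction (closest known type: thermal o-quinone methide cycloadditions of caryophyllene), in which oxygen goes to the tertiary carbon C4, suprafacial addition to the E-alkene puts Me-4 trans to H-5, attack on the open face of the major conformer of 4 (the face that is also epoxidised) gives 4R,5S, and the orientation with H-5 instead of the C6 methylene under the heterodiene gives 1′R.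

**Compound list**
1 | phloroglucinol (benzene-1,3,5-triol) | Oc1cc(O)cc(O)c1 | starting material
2 | 2,4,6-trihydroxybenzene-1,3,5-tricarbaldehyde | O=Cc1c(O)c(C=O)c(O)c(C=O)c1O | intermediate
3 | phenylmagnesium bromide | Br[Mg]c1ccccc1 | starting material
4 | (−)-β-caryophyllene, (1R,4E,9S)-4,11,11-trimethyl-8-methylidenebicyclo[7.2.0]undec-4-ene | C=C1CC/C=C(C)/CC[C@@H]2[C@@H]1CC2(C)C | starting material
5 | tetrakis(bromomagnesium) salt of 6 (one benzylic alkoxide, three phenoxides; racemic) | Br[Mg]OC(c1ccccc1)c1c(O[Mg]Br)c(C=O)c(O[Mg]Br)c(C=O)c1O[Mg]Br | intermediate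
6 | 2,4,6-trihydroxy-5-[hydroxy(phenyl)methyl]benzene-1,3-dicarbaldehyde (racemic; the carbinol centre is lost in 7) | OC(c1ccccc1)c1c(O)c(C=O)c(O)c(C=O)c1O | intermediate
7 | (5E)-5-benzylidene-2,4-dihydroxy-6-oxocyclohexa-1,3-diene-1,3-dicarbaldehyde (phenyl anti to the ring carbonyl that reacts) | O=C1C(C=O)=C(O)C(C=O)=C(O)/C1=C\c1ccccc1 | intermediate
8 | target: 6,8-diformyl-5,7-dihydroxy-4-phenylchroman fused through its C2–C3 bond to C4–C5 of the caryophyllane skeleton (O on C4, CHPh on C5); 1R,4R,5S,9S,1′R; Me-4 trans to H-5, Ph cis to H-5; 8(13)-methylidene and trans-fused gem-dimethylcyclobutane kept | C=C1CC[C@H]2[C@H](c3ccccc3)c3c(O)c(C=O)c(O)c(C=O)c3O[C@]2(C)CC[C@@H]2[C@@H]1CC2(C)C | target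

**Totals**
Total step count: 2. Longest linear sequence: 2 steps (1 → 2 → 8).

**Steps most likely to fail**
The route has only two steps, so both are listed; step 2 is listed twice because its two stages can fail independently.

Step 2, first stage (single Grignard addition). The tris(bromomagnesium) phenoxide of 2 is a deactivated, poorly soluble electrophile. Nothing but stoichiometry stops a second addition, so the yield of mono-adduct is statistical at best. Unreacted 2 is inert in the second stage and double adducts are easily separated. The fallback sets out from 2 and comes back at 6. MOMCl and iPr2NEt in CH2Cl2 convert 2 into 2,4,6-tris(methoxymethoxy)benzene-1,3,5-tricarbaldehyde F1, a soluble trialdehyde of normal electrophilicity. Addition of 3 (0.9 equiv) in THF at −78 °C, chromatography and return of unreacted F1 give 5-[hydroxy(phenyl)methyl]-2,4,6-tris(methoxymethoxy)benzene-1,3-dicarbaldehyde F2. 2 M HCl in THF/H2O at 40 °C removes the three acetals and gives 6, which is heated with 4 as in the second stage of step 2.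

Step 2, second stage (dehydration and cycloaddition). The C1′ epimer is the expected main by-product and has to be removed by chromatography. Adducts from the other alkene face or at the exocyclic alkene, and acid-induced rearrangement of 4 at 80 °C, can lower the yield further. The fallback sets out from 2 and comes back at 8. Boc2O, iPr2NEt and catalytic DMAP in CH2Cl2 give tri-tert-butyl 2,4,6-triformylbenzene-1,3,5-triyl tricarbonate F3. Addition of 3 (1.0 equiv) in THF at −78 °C with 4 (3 equiv) present is followed by a shift of the neighbouring Boc group to the new alkoxide. This gives tert-butyl [2-(bromomagnesiooxy)-4,6-bis(tert-butoxycarbonyloxy)-3,5-diformylphenyl](phenyl)methyl carbonate F4, and the freed phenoxide deactivates the two remaining formyl groups. Below 0 °C F4 loses tert-butyl carbonate and gives the bis(tert-butyl carbonate) of o-quinone methide 7 F5, an uncharged and more electrophilic heterodiene formed cold and without acid. Whether F5 adopts the reactive geometry next to the carbonate group is open. Cycloaddition under kinetic control gives the bis(tert-butyl carbonate) of 8 F6, and K2CO3 in MeOH at 0 °C frees 8.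

Step 1 (threefold Duff formylation). The reaction is known but low-yielding, because 1 partly resinifies with the formaldehyde equivalents before all three positions are formylated. The fallback sets out from 1 and comes back at 2. Vilsmeier–Haack formylation (POCl3, DMF; then H2O) stops cleanly after two formyl groups and gives 2,4,6-trihydroxybenzene-1,3-dicarbaldehyde F7. The one remaining position is then formylated by the Rieche method (Cl2CHOMe, TiCl4, CH2Cl2, 0 → 20 °C; aqueous work-up), where coordination of TiCl4 to the phenol oxygens delivers the electrophile to the free carbon, to give 2.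

**Further compounds**
F1 | step 2 | 2,4,6-tris(methoxymethoxy)benzene-1,3,5-tricarbaldehyde | COCOc1c(C=O)c(OCOC)c(C=O)c(OCOC)c1C=O
F2 | step 2 | 5-[hydroxy(phenyl)methyl]-2,4,6-tris(methoxymethoxy)benzene-1,3-dicarbaldehyde (racemic) | COCOc1c(C=O)c(OCOC)c(C=O)c(OCOC)c1C(O)c1ccccc1
F3 | step 2 | tri-tert-butyl 2,4,6-triformylbenzene-1,3,5-triyl tricarbonate | CC(C)(C)OC(=O)Oc1c(C=O)c(OC(=O)OC(C)(C)C)c(C=O)c(OC(=O)OC(C)(C)C)c1C=O
F4 | step 2 | tert-butyl [2-(bromomagnesiooxy)-4,6-bis(tert-butoxycarbonyloxy)-3,5-diformylphenyl](phenyl)methyl carbonate (racemic) | CC(C)(C)OC(=O)OC(c1ccccc1)c1c(O[Mg]Br)c(C=O)c(OC(=O)OC(C)(C)C)c(C=O)c1OC(=O)OC(C)(C)C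
F5 | step 2 | bis(tert-butyl carbonate) of o-quinone methide 7 (E) | O=C1C(C=O)=C(OC(=O)OC(C)(C)C)C(C=O)=C(OC(=O)OC(C)(C)C)/C1=C\c1ccccc1
F6 | step 2 | bis(tert-butyl carbonate) of 8 (both phenolic hydroxy groups protected; 1R,4R,5S,9S,1′R) | C=C1CC[C@H]2[C@H](c3ccccc3)c3c(OC(=O)OC(C)(C)C)c(C=O)c(OC(=O)OC(C)(C)C)c(C=O)c3O[C@]2(C)CC[C@@H]2[C@@H]1CC2(C)C
F7 | step 1 | 2,4,6-trihydroxybenzene-1,3-dicarbaldehyde | O=Cc1c(O)cc(O)c(C=O)c1O
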